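**Retrosynthetic overview** (flavanone unit: rings A/C/B = benzo/pyranone/aryl; flavone unit: rings D/F/E = benzo/pyranone/aryl)
1. Target 12 ⇐ 11 by hydrogenolysis of four benzyl ethers; the ring A methyl ether stays.
2. 11 ⇐ 9: both pyranone rings are closed in one flask from a fully open chalcone/1,3-diketone, by enantioselective oxa-Michael addition (ring C, C2 = S) followed by cyclodehydration (ring F).
3. 9 ⇐ 7 + 8 by Claisen–Schmidt condensation; 7 ⇐ 4 + 5 by borylation/Suzuki coupling (ring B–ring D bond).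
4. 4 ⇐ 2 + 3 by enolate aroylation; 2 ⇐ 1 by iodination ortho to the free phenol, which fixes the C8 linkage of the flavone.
5. Ring order: rings A, B, D and E are bought as benzenoid building blocks; rings C and F are formed together in step 5.

Assumption: 1 is bought as the catalogue dibenzyl ether (otherwise one step from 2,4,6-trihydroxyacetophenone, BnBr, K2CO3); the sense of induction of the thiourea in step 5 is not assigned in advance, and the pseudoenantiomer used is the one with which a model run on 2',6'-dihydroxy-4'-methoxychalcone gives (2S)-pinostrobin; the ring B–ring D axis is not a defined stereo element in the target.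

**Step 1**
Reactants: 1 1-[2,4-bis(benzyloxy)-6-hydroxyphenyl]ethan-1-one
Product: 2 1-[4,6-bis(benzyloxy)-2-hydroxy-3-iodophenyl]ethan-1-one
Conditions: NIS (1.05 equiv), TFA (10 mol%), MeCN, 0 °C to rt, dark
Reagents that add atoms: N-iodosuccinimide, O=C1CCC(=O)N1I
Why: Electrophilic aromatic iodination of the chelated phenol goes to C3 (ortho to the free OH, para to the 6-benzyloxy group) because C5 is buried between two benzyloxy groups, and this iodide later places the biaryl bond at C8 of the flavone.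

**Step 2**
Reactants: 2 1-[4,6-bis(benzyloxy)-2-hydroxy-3-iodophenyl]ethan-1-one; 3 4-(benzyloxy)benzoyl chloride
Product: 4 1-[4,6-bis(benzyloxy)-2-hydroxy-3-iodophenyl]-3-[4-(benzyloxy)phenyl]propane-1,3-dione
Conditions: LiN(SiMe3)2 (3.2 equiv), THF, −78 to −10 °C; then 3 (1.05 equiv), −78 °C to rt; aq. HCl work-up
Reagents that add atoms: none
Why: Claisen-type C-aroylation of the lithium phenoxide/enolate dianion (a one-pot Baker–Venkataraman equivalent) gives the 1,3-diketone, the third equivalent of base deprotonating the product to stop over-acylation, and the aryl iodide is inert to the amide base at low temperature.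

**Step 3**
Reactants: 4 1-[4,6-bis(benzyloxy)-2-hydroxy-3-iodophenyl]-3-[4-(benzyloxy)phenyl]propane-1,3-dione; 5 4-(benzyloxy)-3-bromobenzaldehyde
Product: 7 4-(benzyloxy)-3-{2,4-bis(benzyloxy)-5-[3-[4-(benzyloxy)phenyl]-3-oxopropanoyl]-6-hydroxyphenyl}benzaldehyde, via pinacol boronate 6 (not isolated)
Conditions: 5 (1.3 equiv), B2pin2 (1.35 equiv), PdCl2(dppf) (3 mol%), KOAc (3 equiv), 1,4-dioxane, 90 °C; then 4 (1.0 equiv), Pd(OAc)2 (5 mol%), SPhos (10 mol%), aq. K3PO4, 70 °C, same pot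
Reagents that add atoms: bis(pinacolato)diboron, CC1(C)OB(OC1(C)C)B1OC(C)(C)C(C)(C)O1 (supplies the boryl group of 6)
Why: One-pot Miyaura borylation/Suzuki–Miyaura cross-coupling, in which zerovalent palladium first borylates bromide 5 and the bulky electron-rich phosphine SPhos then carries the tri-ortho-substituted coupling with iodide 4, whose diketone sits as an unreactive enolate while the aldehyde is tolerated.

**Step 4**
Reactants: 7 4-(benzyloxy)-3-{2,4-bis(benzyloxy)-5-[3-[4-(benzyloxy)phenyl]-3-oxopropanoyl]-6-hydroxyphenyl}benzaldehyde; 8 1-(2,6-dihydroxy-4-methoxyphenyl)ethan-1-one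
Product: 9 1-{4,6-bis(benzyloxy)-3-[2-(benzyloxy)-5-[(1E)-3-(2,6-dihydroxy-4-methoxyphenyl)-3-oxoprop-1-en-1-yl]phenyl]-2-hydroxyphenyl}-3-[4-(benzyloxy)phenyl]propane-1,3-dione
Conditions: 8 (1.5 equiv), KOH (50% aq., 15 equiv), EtOH, 0 °C to rt, 48 h, argon; then cold 1 M HCl to pH 5, fast extraction, chromatography
Reagents that add atoms: none
Why: Claisen–Schmidt (crossed aldol) condensation, in which the diketone of 7 is masked as its hindered enolate (its aldol adducts revert) so that only the methyl ketone enolate of 8 adds to the non-enolisable aldehyde and E1cB dehydration gives the E-enone, which stays open as its phenolate until cold mild acidification.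

**Step 5**
Reactants: 9 1-{4,6-bis(benzyloxy)-3-[2-(benzyloxy)-5-[(1E)-3-(2,6-dihydroxy-4-methoxyphenyl)-3-oxoprop-1-en-1-yl]phenyl]-2-hydroxyphenyl}-3-[4-(benzyloxy)phenyl]propane-1,3-dione
Product: 11 (2S)-2-{4-(benzyloxy)-3-[5,7-bis(benzyloxy)-2-[4-(benzyloxy)phenyl]-4-oxo-4H-chromen-8-yl]phenyl}-5-hydroxy-7-methoxy-2,3-dihydro-4H-chromen-4-one, via flavanone diketone 10 (not isolated)
Conditions: N-[3,5-bis(trifluoromethyl)phenyl]thiourea of 9-amino-9-deoxy-epi-quinidine or 9-amino-9-deoxy-epi-quinine (10 mol%, using the pseudoenantiomer that gives 2S), toluene, −20 °C, 48 h; then TsOH·H2O (30 mol%), 60 °C, 3 h, same flask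
Reagents that add atoms: none
Why: Proposed new method: the quinuclidine nitrogen acts as general base on either ring A hydroxyl (both give the same product) while the thiourea hydrogen-bonds the enone carbonyl, so the 6-endo-trig oxa-Michael addition closes ring C inside a chiral ion pair and sets C2 as S (closest known reaction: bifunctional cinchona-thiourea-catalysed intramolecular oxa-Michael cyclisation of 2'-hydroxychalcones and alkylidene β-keto esters to flavanones), after which TsOH quenches the amine and drives the acid-catalysed cyclodehydration of the o-hydroxyaryl 1,3-diketone through the only free phenol on ring D to give the 8-aryl flavone (ring F) under conditions where flavanones are expected to be configurationally stable.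

**Step 6**
Reactants: 11 (2S)-2-{4-(benzyloxy)-3-[5,7-bis(benzyloxy)-2-[4-(benzyloxy)phenyl]-4-oxo-4H-chromen-8-yl]phenyl}-5-hydroxy-7-methoxy-2,3-dihydro-4H-chromen-4-one
Product: 12 (2S)-2-{3-[5,7-dihydroxy-2-(4-hydroxyphenyl)-4-oxo-4H-chromen-8-yl]-4-hydroxyphenyl}-5-hydroxy-7-methoxy-2,3-dihydro-4H-chromen-4-one
Conditions: H2 (1 atm), Pd/C (10 wt% Pd on carbon), EtOAc/MeOH 1:1, rt, stopped after uptake of 4 equiv H2
Reagents that add atoms: none
Why: Heterogeneous hydrogenolysis of the four benzyl aryl ethers under neutral conditions leaves the aryl methyl ether, both carbonyls, the flavone C2=C3 bond and the base-sensitive C2 stereocentre untouched.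

**Compound list**
1 | 1-[2,4-bis(benzyloxy)-6-hydroxyphenyl]ethan-1-one | CC(=O)c1c(O)cc(OCc2ccccc2)cc1OCc1ccccc1 | starting material
2 | 1-[4,6-bis(benzyloxy)-2-hydroxy-3-iodophenyl]ethan-1-one | CC(=O)c1c(O)c(I)c(OCc2ccccc2)cc1OCc1ccccc1 | intermediate
3 | 4-(benzyloxy)benzoyl chloride | O=C(Cl)c1ccc(OCc2ccccc2)cc1 | starting material
4 | 1-[4,6-bis(benzyloxy)-2-hydroxy-3-iodophenyl]-3-[4-(benzyloxy)phenyl]propane-1,3-dione | O=C(CC(=O)c1ccc(OCc2ccccc2)cc1)c1c(O)c(I)c(OCc2ccccc2)cc1OCc1ccccc1 | intermediate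
5 | 4-(benzyloxy)-3-bromobenzaldehyde | O=Cc1ccc(OCc2ccccc2)c(Br)c1 | starting material
6 | 4-(benzyloxy)-3-(4,4,5,5-tetramethyl-1,3,2-dioxaborolan-2-yl)benzaldehyde (not isolated) | O=Cc1ccc(OCc2ccccc2)c(c1)B1OC(C)(C)C(C)(C)O1 | intermediate
7 | 4-(benzyloxy)-3-{2,4-bis(benzyloxy)-5-[3-[4-(benzyloxy)phenyl]-3-oxopropanoyl]-6-hydroxyphenyl}benzaldehyde | O=Cc1ccc(OCc2ccccc2)c(c1)-c1c(O)c(C(=O)CC(=O)c2ccc(OCc3ccccc3)cc2)c(OCc2ccccc2)cc1OCc1ccccc1 | intermediate
8 | 1-(2,6-dihydroxy-4-methoxyphenyl)ethan-1-one | CC(=O)c1c(O)cc(OC)cc1O | starting material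
9 | 1-{4,6-bis(benzyloxy)-3-[2-(benzyloxy)-5-[(1E)-3-(2,6-dihydroxy-4-methoxyphenyl)-3-oxoprop-1-en-1-yl]phenyl]-2-hydroxyphenyl}-3-[4-(benzyloxy)phenyl]propane-1,3-dione | COc1cc(O)c(C(=O)/C=C/c2ccc(OCc3ccccc3)c(c2)-c2c(O)c(C(=O)CC(=O)c3ccc(OCc4ccccc4)cc3)c(OCc3ccccc3)cc2OCc2ccccc2)c(O)c1 | intermediate
10 | 1-{4,6-bis(benzyloxy)-3-[2-(benzyloxy)-5-[(2S)-5-hydroxy-7-methoxy-4-oxo-3,4-dihydro-2H-chromen-2-yl]phenyl]-2-hydroxyphenyl}-3-[4-(benzyloxy)phenyl]propane-1,3-dione (not isolated) | COc1cc(O)c2c(c1)O[C@H](c1ccc(OCc3ccccc3)c(c1)-c1c(O)c(C(=O)CC(=O)c3ccc(OCc4ccccc4)cc3)c(OCc3ccccc3)cc1OCc1ccccc1)CC2=O | intermediate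
11 | (2S)-2-{4-(benzyloxy)-3-[5,7-bis(benzyloxy)-2-[4-(benzyloxy)phenyl]-4-oxo-4H-chromen-8-yl]phenyl}-5-hydroxy-7-methoxy-2,3-dihydro-4H-chromen-4-one | COc1cc(O)c2c(c1)O[C@H](c1ccc(OCc3ccccc3)c(-c3c(OCc4ccccc4)cc(OCc4ccccc4)c4c(=O)cc(-c5ccc(OCc6ccccc6)cc5)oc34)c1)CC2=O | intermediate
12 | (2S)-2-{3-[5,7-dihydroxy-2-(4-hydroxyphenyl)-4-oxo-4H-chromen-8-yl]-4-hydroxyphenyl}-5-hydroxy-7-methoxy-2,3-dihydro-4H-chromen-4-one (7-O-methyl ether of (2S)-2,3-dihydroamentoflavone) | COc1cc(O)c2c(c1)O[C@H](c1ccc(O)c(-c3c(O)cc(O)c4c(=O)cc(-c5ccc(O)cc5)oc34)c1)CC2=O | target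

**Totals**
Total step count: 6. Longest linear sequence: 6 (1 → 2 → 4 → 7 → 9 → 11 → 12).

**Three steps most likely to fail, with fallbacks**

Step 5 (highest risk). The enantioselectivity on an unactivated 2',6'-dihydroxychalcone is unproven, the uncatalysed ring closure can compete, and the large substrate offers the catalyst extra binding sites. The fallback sets out from 9 and comes back at 11. Compound 9 is treated with TsOH·H2O alone in toluene at 60 °C, which closes both rings without stereocontrol and gives the racemic tetrabenzyl ether F1. F1 is separated by preparative chiral SFC (amylose tris(3,5-dimethylphenylcarbamate) phase) into 11 and the (2R)-tetrabenzyl ether F2. F2 is returned to F1 by NaOAc in EtOH at reflux (ring opening to the chalcone and reclosure) and recycled.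

Step 4. The dianion of unprotected 8 enolises slowly, the diketone may suffer side reactions under KOH, and the chalcone can partly close to racemic flavanone on work-up. The fallback sets out from 7 (with 8) and comes back at 12. Compound 8 is monobenzylated (BnBr 1.0 equiv, K2CO3, acetone, reflux) to 1-[2-(benzyloxy)-6-hydroxy-4-methoxyphenyl]ethan-1-one F3. F3 condenses with 7 under KOH/EtOH (mono-phenol acetophenones condense well and their chalcones do not close spontaneously) to the 6'-O-benzyl chalcone F4. The same thiourea/TsOH one-flask double ring closure (pseudoenantiomer selected for 2S) gives, by way of the 5-O-benzyl flavanone diketone F5, the pentabenzyl ether F6. Hydrogenolysis (H2, Pd/C) of all five benzyl groups returns to 12.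

Step 3. The iodide is hindered, electron-rich and carries a free phenol and an acidic diketone, so slow oxidative addition, protodeiodination and base-induced aldehyde/diketone condensation are possible. The fallback sets out from 2 (with 5) and comes back at 7. Bromide 5 is masked as 2-[4-(benzyloxy)-3-bromophenyl]-1,3-dioxolane F7 (ethylene glycol, TsOH, toluene, Dean–Stark). F7 is borylated (B2pin2, PdCl2(dppf), KOAc) to the pinacol boronate F8. F8 is coupled with the simpler iodoacetophenone 2 (Pd(OAc)2, SPhos, K3PO4) to the biaryl methyl ketone F9, so the coupling is done before the diketone exists and with the aldehyde protected. Aroylation of F9 with 3 (LiN(SiMe3)2, THF) gives the diketone acetal F10, and PPTS in wet acetone at rt unmasks the aldehyde to give 7.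

**Further compounds**
F1 | step 5 | racemic 2-{4-(benzyloxy)-3-[5,7-bis(benzyloxy)-2-[4-(benzyloxy)phenyl]-4-oxo-4H-chromen-8-yl]phenyl}-5-hydroxy-7-methoxy-2,3-dihydro-4H-chromen-4-one | COc1cc(O)c2c(c1)OC(c1ccc(OCc3ccccc3)c(-c3c(OCc4ccccc4)cc(OCc4ccccc4)c4c(=O)cc(-c5ccc(OCc6ccccc6)cc5)oc34)c1)CC2=O
F2 | step 5 | (2R)-2-{4-(benzyloxy)-3-[5,7-bis(benzyloxy)-2-[4-(benzyloxy)phenyl]-4-oxo-4H-chromen-8-yl]phenyl}-5-hydroxy-7-methoxy-2,3-dihydro-4H-chromen-4-one | COc1cc(O)c2c(c1)O[C@@H](c1ccc(OCc3ccccc3)c(-c3c(OCc4ccccc4)cc(OCc4ccccc4)c4c(=O)cc(-c5ccc(OCc6ccccc6)cc5)oc34)c1)CC2=O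
F3 | step 4 | 1-[2-(benzyloxy)-6-hydroxy-4-methoxyphenyl]ethan-1-one | CC(=O)c1c(O)cc(OC)cc1OCc1ccccc1
F4 | step 4 | 1-{4,6-bis(benzyloxy)-3-[2-(benzyloxy)-5-[(1E)-3-[2-(benzyloxy)-6-hydroxy-4-methoxyphenyl]-3-oxoprop-1-en-1-yl]phenyl]-2-hydroxyphenyl}-3-[4-(benzyloxy)phenyl]propane-1,3-dione | COc1cc(O)c(C(=O)/C=C/c2ccc(OCc3ccccc3)c(c2)-c2c(O)c(C(=O)CC(=O)c3ccc(OCc4ccccc4)cc3)c(OCc3ccccc3)cc2OCc2ccccc2)c(OCc2ccccc2)c1
F5 | step 4 | 1-{4,6-bis(benzyloxy)-3-[2-(benzyloxy)-5-[(2S)-5-(benzyloxy)-7-methoxy-4-oxo-3,4-dihydro-2H-chromen-2-yl]phenyl]-2-hydroxyphenyl}-3-[4-(benzyloxy)phenyl]propane-1,3-dione | COc1cc(OCc2ccccc2)c2c(c1)O[C@H](c1ccc(OCc3ccccc3)c(c1)-c1c(O)c(C(=O)CC(=O)c3ccc(OCc4ccccc4)cc3)c(OCc3ccccc3)cc1OCc1ccccc1)CC2=O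
F6 | step 4 | (2S)-5-(benzyloxy)-2-{4-(benzyloxy)-3-[5,7-bis(benzyloxy)-2-[4-(benzyloxy)phenyl]-4-oxo-4H-chromen-8-yl]phenyl}-7-methoxy-2,3-dihydro-4H-chromen-4-one | COc1cc(OCc2ccccc2)c2c(c1)O[C@H](c1ccc(OCc3ccccc3)c(-c3c(OCc4ccccc4)cc(OCc4ccccc4)c4c(=O)cc(-c5ccc(OCc6ccccc6)cc5)oc34)c1)CC2=O
F7 | step 3 | 2-[4-(benzyloxy)-3-bromophenyl]-1,3-dioxolane | Brc1cc(ccc1OCc1ccccc1)C1OCCO1
F8 | step 3 | 2-[2-(benzyloxy)-5-(1,3-dioxolan-2-yl)phenyl]-4,4,5,5-tetramethyl-1,3,2-dioxaborolane | CC1(C)OB(OC1(C)C)c1cc(ccc1OCc1ccccc1)C1OCCO1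
F9 | step 3 | 1-{4,6-bis(benzyloxy)-3-[2-(benzyloxy)-5-(1,3-dioxolan-2-yl)phenyl]-2-hydroxyphenyl}ethan-1-one | CC(=O)c1c(O)c(-c2cc(ccc2OCc2ccccc2)C2OCCO2)c(OCc2ccccc2)cc1OCc1ccccc1
F10 | step 3 | 1-{4,6-bis(benzyloxy)-3-[2-(benzyloxy)-5-(1,3-dioxolan-2-yl)phenyl]-2-hydroxyphenyl}-3-[4-(benzyloxy)phenyl]propane-1,3-dione | O=C(CC(=O)c1ccc(OCc2ccccc2)cc1)c1c(O)c(-c2cc(ccc2OCc2ccccc2)C2OCCO2)c(OCc2ccccc2)cc1OCc1ccccc1
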